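- If the rate law and the late X readings part, I read the gap as a leak of X, and I carry that leak to the red flask.

| flask | Q | Z | G | time |
|---|---|---|---|---|
| teal | 0.100 M | 0.200 M | 0.00500 M |  |
| grey | 0.100 M | 0.200 M | 0.0150 M |  |
| ochre | 0.100 M | 0.100 M | 0.00500 M |  |
| amber | 0.300 M | 0.200 M | 0.00500 M |  |
| red | 0.400 M | 0.800 M | 0.00500 M | 110 s |

| run | time / s | [X] / M |
|---|---|---|
| teal run | 4.9 | 0.0049 |
| teal run | 15 | 0.0093 |
| teal run | 28 | 0.0175 |
| teal run | 45 | 0.0253 |
| teal run | 64 | 0.0328 |
| teal run | 86 | 0.0366 |
| teal run | 110 | 0.0387 |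
| grey run | 4.9 | 0.0051 |
| grey run | 15 | 0.0184 |
| grey run | 28 | 0.0290 |
| grey run | 45 | 0.0395 |
| grey run | 64 | 0.0460 |
| grey run | 86 | 0.0472 |
| grey run | 110 | 0.0488 |
| ochre run | 4.9 | 0.0013 |
| ochre run | 15 | 0.0039 |
| ochre run | 28 | 0.0090 |
| ochre run | 45 | 0.0150 |
| ochre run | 64 | 0.0173 |
| ochre run | 86 | 0.0208 |
| ochre run | 110 | 0.0225 |
| amber run | 4.9 | 0.0107 |
| amber run | 15 | 0.0313 |
| amber run | 28 | 0.0544 |
| amber run | 45 | 0.0744 |
| amber run | 64 | 0.0892 |
| amber run | 86 | 0.0977 |
| amber run | 110 | 0.0995 |

(readings scatter by 8 × 10⁻⁴ M)

- Overall: Q + Z -> X, with G as catalyst.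
- Constant volume, constant temperature.
- "The second partner" is Z.
- An order is taken over about fifteen percent of the charge, up and down.

* apparent order in [G] of the starting rate, round the charge of the teal run (the rate where two percent of its Q have turned into X)
* apparent order in [Z] of the starting rate, round the charge of the teal run (the rate where two percent of its Q have turned into X)
* X in the red run at 110 s, as a share of the Q charged

- Integrating a second-order law, rate = k × Q × Z, up to the readings at 28 s gives a constant of 0.0360 M⁻¹ s⁻¹ for teal, 0.0664 M⁻¹ s⁻¹ for grey and 0.0353 M⁻¹ s⁻¹ for ochre.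
- Grey, at 3.00 times the G of teal, has 1.84 times the teal constant, so I read an order in G of 0.557. Ochre, at half the Z of teal, runs on these constants at 0.491 of the teal rate, so I read an order in Z of 1.03.
- My first way uses amber, where Z is the limiting reagent. Integrating the law to the middle of the last interval, 86 s to 110 s, leaves 44.1% of the Z. Over that interval the law then makes 4.78% of the Q charged, but X climbs by 0.600%. Dividing that gap by the X standing and the interval gives 0.00529 s⁻¹.
- My second way uses grey, with a different charge and more G, and with Q as the limiting reagent. The law leaves 35.3% of the Q and makes 7.61% of the charge, while X climbs by 1.60%. This gives 0.00522 s⁻¹.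
- The two readings agree, so I trust their mean, 0.00525 s⁻¹, as the loss constant of X, the chance per second that a formed X leaves. It gives X a half-life of 132 s.
- I follow one Q molecule in the red flask, which has the G of teal. Taking Z as it stands when half of the Q has gone, Q turns with a pseudo-first-order constant of 0.0216 s⁻¹, which is faster than the leak. Each X then faces the leak, so the two chained forks keep pf/(pf − kd) × (e^(−kd·t) − e^(−pf·t)), which is 61.9% of the charge at 110 s.
- The forecast gives 0.55 in G, 1 in Z and 79% for the red flask, holding that “the catalyst dies on a clock”. Its figure stands above mine by 17 percentage points.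

    2 G ⇌ G2, settled at all times (1960 M⁻¹)
    G + Q + Z → X + G (37.70 M⁻² s⁻¹)
    X → Jo (0.006310 s⁻¹)
    Q + Z + X → 2 X (0.3220 M⁻² s⁻¹)

- The red flask gives 56.4% of its Q as X at 110 s, with orders of 0.56 in G and 1.0 in Z. The forecast stands 23 points too high, and the step from X to Jo is the main reason: the same red flask without that step reaches 99.9%, which is 43 points more. My loss constant of 0.00525 s⁻¹ put the red flask at 61.9%, which is 5.5 points above what it gives. At the constant of that step, 0.00631 s⁻¹, the X standing in the red flask at 110 s leaks 0.00356 s⁻¹ of the charge each second.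

(The earlier runs and the new flask are simulated for substances that don't exist, and the scatter is random.)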